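## The problem

The target is a chroman: a fully substituted benzene ring fused along C4a–C8a to a dihydropyran that carries a gem-dimethyl group at C2 and a secondary carbinol at C4. Round the benzene ring, C5 bears hydroxyl, C6 methyl, C7 hydroxyl, C8 the 3-phenylpropanoyl chain and C8a the ring oxygen. Three phloroglucinol-type oxygens must therefore be told apart, and methyl and acyl must each sit between the right pair, which electrophilic substitution of a nearly symmetric phloroglucinol does poorly. C4 (R) is the only stereocentre; nothing in the molecule can steer it, so it must come from a reagent-controlled step or a resolution and then be carried unchanged. That carbinol is benzylic and stands ortho, ortho and para to three oxygen donors, so acid ionises it (racemisation, elimination to the 2H-chromene) and hydrogenolysis cleaves it; the free acylphloroglucinol is also sensitive to oxidants and strong base. Protecting groups must therefore leave under nearly neutral, non-reductive conditions. The feature that invites a de novo arene construction is that the C4a–C8a edge is the enol-ether double bond of a 5,6-dihydro-4H-pyran (O1–C8a=C4a–C4), which can hold the C4 carbinol before any aromatic ring exists. The remaining ring atoms C5(O), C6(Me), C7(O) and C8(H) match what a ketene carbon, the two carbons of a methyl-substituted ynol ether and a diazo-derived CH deliver.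

## Retrosynthesis

**Target 25 from ketone 24.** Only the O4–Si and O7–Si bonds are cut. Silicon on both oxygens allows one buffered fluoride treatment at the end; benzyl ethers would need hydrogenolysis or a Lewis acid, and both attack the C4–O bond. The forward step must free a hindered benzylic silyl ether without ionising C4.

**Ketone 24 from bromide 20 and amide 22.** The C8–C(=O) bond is cut. Acid-mediated C-acylation would make the same bond but the C4 ether cannot stand the acid, and an anionic acyl shift from O5 cannot reach C8 past the C6 methyl group. A C8 carbanion (dilithio species 23) and the N-methoxy-N-methylamide 22, one step from acid 21, avoid both. The forward step needs halogen–lithium exchange on a phenoxide and acylation that outruns silyl migration from O7.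

**Bromide 20 from phenol 19.** The C8–Br bond is cut. C8 is the only ring C–H, para to the free hydroxyl, so no regiochemical question arises.

**Phenol 19 from diazoketone 10 and siloxyalkyne 14.** This cut carries the plan. C5–C6, C7–C8 and C4a–C5 are disconnected; in the forward sense the C8–C8a link comes from the 1,2-shift of the Wolff rearrangement. Cutting the pyran ring instead would leave a preformed phloroglucinol with its regiochemical ambiguity. Here the polarity of the two partners places methyl between the two different oxygens. The precursors are a monocyclic dihydropyran that already holds the stereocentre and a three-carbon alkyne. The forward cascade runs through vinylketene 15, cyclobutenone 16, dienylketene 17 and cyclohexadienone 18.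

**Siloxyalkyne 14 from ethyl acetate 11.** The alkyne is traced to an ester plus one carbenoid carbon, through dibromo enolate 12 and ynolate 13. The forward step must silylate the ynolate on oxygen, which a bulky silyl group secures.

**Diazoketone 10 from methyl ketone 8, and 8 from ester 6.** The diazo group is introduced by diazo transfer to the activated diketone 9 and not by acylating a diazoalkane, which would add as a dipole to the conjugated double bond. Ketone 8 comes from ester 6 through Weinreb amide 7 in one flask.

**Ester 6 from alcohol 5 and ketone 4.** The C4–H bond is the stereogenic cut. Reducing the ketone at the monocyclic stage means the carbinol is never unprotected next to an electron-rich arene. The forward step needs face-selective hydride delivery to a cyclic enone.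

**Ketone 4 from mesityl oxide 1 and diethyl oxalate 2.** The C2–C3 bond (Claisen) and the O1–C6 bond (oxa-Michael) are cut, with diketo ester 3 in between. Both precursors are bulk chemicals and the ring closes in the same flask.

## Roads not taken

**Alternative 1: carbonylative union of the side chain.** Both bonds to the ketone carbon are cut, C8–C(=O) and C(=O)–CH2. In the forward sense the dibenzyl bromide A2, carbon monoxide A4 and the alkylborane A3 combine on a zerovalent palladium phosphine catalyst: oxidative addition, CO insertion, alkyl transfer from boron and reductive elimination give ketone A1.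
- Merits: no organolithium, no separate amide, and the free C4 carbinol is tolerated.
- Weak points: oxidative addition into a di-ortho-substituted, electron-rich bromide is slow, so direct coupling without CO and β-hydride loss from the alkyl group compete. The benzyl ethers of A1 must then be removed next to a doubly activated benzylic C–O bond. The plan also says nothing about how the ring and stereocentre of A2 are made.
- Comparison: for the side chain alone this road is at least as good as steps 9 and 10 of the chosen route. The chosen plan sets against it a fluoride-only endgame and an arene whose substitution pattern is fixed by construction.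

**Alternative 2: aryne and enal annulation.** O1–C8a, C4–C4a and O1–C2 are cut. A fluoride source releases the aryne from silyl triflate A6; the carbonyl group of enal A7 adds across it, the benzoxete opens to an ortho-quinone methide, and oxa-6π closure gives chromene A5.
- Merits: the pyran ring with its gem-dimethyl group forms in one mild step without light, and the alkoxy group next to the aryne directs the oxygen to the distal carbon.
- Weak points: A5 has neither the C4 oxygen nor the stereocentre. Asymmetric epoxidation of such chromenes is well established, but hydride opens the epoxide at the benzylic carbon and leaves the hydroxyl at C3, so a longer redox detour is needed. A6 needs several steps and the same oxygen differentiation, and the benzyl ethers return.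
- Comparison: the ring-forming step is simpler than a photochemical benzannulation. The chosen plan sets against it a C4 carbinol that is in place, with its configuration, before the arene exists.

**Alternative 3: asymmetric Prins-type annulation.** C3–C4 and O1–C2 are cut. A confined chiral Brønsted acid activates aldehyde A9, alkene A10 adds to the carbonyl carbon, and the phenol oxygen traps the tertiary cation to give chromanol A8.
- Merits: ring and stereocentre arise in one catalytic step from an achiral aldehyde and a feedstock alkene. If it worked as hoped it would be several steps shorter than the chosen route.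
- Weak points: the aldehyde is donor-rich and internally hydrogen-bonded, hence a weak electrophile. Carbonyl-ene and double-addition paths compete. A8 is the kind of benzylic alcohol that strong acid ionises, so the catalyst may erode the centre it has just set. Enantiocontrol on this substrate class is not established, and the benzyl ethers return.
- Comparison: this road is better in step economy. The chosen plan sets against it known reaction types throughout, a stereocentre set by ketone reduction away from any acid, and silyl ethers that leave under buffered fluoride.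

Key step: step 7

Assumption: in the reduction of 4 the conjugated enol-ether flank of the carbonyl group is taken to act as the larger substituent, as the aryl ring does in chroman-4-ones; this fixes the (S)-oxazaborolidine for the (4R)-alcohol, and the (R)-catalyst would be used if the sense proved opposite.

## Route

Step 1
Reactants: 1 mesityl oxide; 2 diethyl oxalate
Product: 4 ethyl 6,6-dimethyl-4-oxo-5,6-dihydro-4H-pyran-2-carboxylate, via ethyl 6-methyl-2,4-dioxohept-5-enoate 3 (not isolated)
Conditions: NaOEt, EtOH, 0 °C to rt; then HCl/EtOH, reflux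
Reagents that add atoms: none
Why: Crossed Claisen condensation of the methyl ketone with the non-enolisable oxalate gives the enolate of 3; acid then promotes 6-endo oxa-Michael addition of the C2 enol oxygen to the β,β-dimethyl enone, a long-known closure for this type of diketo ester.

Step 2
Reactants: 4 ethyl 6,6-dimethyl-4-oxo-5,6-dihydro-4H-pyran-2-carboxylate
Product: 5 ethyl (4R)-4-hydroxy-6,6-dimethyl-5,6-dihydro-4H-pyran-2-carboxylate
Conditions: (S)-2-methyl-CBS-oxazaborolidine (0.2 equiv), BH3·SMe2, THF, −20 °C; MeOH quench
Reagents that add atoms: none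
Why: Corey–Bakshi–Shibata reduction; the ketone should bind the catalyst boron with its conjugated flank away from the B-methyl group, and hydride from the nitrogen-bound borane then reaches the face that gives the (4R)-alcohol, while the ester and the electron-poor enol ether are inert to borane at this temperature.

Step 3
Reactants: 5 ethyl (4R)-4-hydroxy-6,6-dimethyl-5,6-dihydro-4H-pyran-2-carboxylate
Product: 6 ethyl (4R)-4-(tert-butyldimethylsilyloxy)-6,6-dimethyl-5,6-dihydro-4H-pyran-2-carboxylate
Conditions: TBSCl, imidazole, DMF, rt
Reagents that add atoms: tert-butyldimethylsilyl chloride, CC(C)(C)[Si](C)(C)Cl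
Why: Standard silylation of a secondary allylic alcohol; the tert-butyldimethylsilyl ether is chosen to survive Grignard reagents, amide bases, light, heat and organolithiums and to leave with fluoride.

Step 4
Reactants: 6 ethyl (4R)-4-(tert-butyldimethylsilyloxy)-6,6-dimethyl-5,6-dihydro-4H-pyran-2-carboxylate
Product: 8 1-[(4R)-4-(tert-butyldimethylsilyloxy)-6,6-dimethyl-5,6-dihydro-4H-pyran-2-yl]ethan-1-one, via Weinreb amide 7 (not isolated)
Conditions: MeNH(OMe)·HCl, i-PrMgCl, THF, −20 °C; then MeMgBr, −20 to 0 °C; aq NH4Cl
Reagents that add atoms: methylmagnesium bromide, C[Mg]Br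
Why: Ester aminolysis by the chloromagnesium amide of N,O-dimethylhydroxylamine, then Grignard addition to the Weinreb amide in the same flask; the magnesium chelate of the tetrahedral adduct stops the addition at the ketone.

Step 5
Reactants: 8 1-[(4R)-4-(tert-butyldimethylsilyloxy)-6,6-dimethyl-5,6-dihydro-4H-pyran-2-yl]ethan-1-one
Product: 10 1-[(4R)-4-(tert-butyldimethylsilyloxy)-6,6-dimethyl-5,6-dihydro-4H-pyran-2-yl]-2-diazoethan-1-one, via trifluoroacetyl diketone 9 (not isolated)
Conditions: LiN(SiMe3)2, THF, −78 °C; CF3CO2CH2CF3; then MsN3, Et3N, H2O, MeCN, rt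
Reagents that add atoms: methanesulfonyl azide, CS(=O)(=O)N=[N+]=[N-]
Why: Detrifluoroacetylative diazo transfer; the kinetic methyl enolate is trifluoroacetylated and the activated diketone 9 takes the diazo group from the sulfonyl azide with loss of the trifluoroacetyl group, the standard entry to unsaturated diazoketones because it keeps diazomethane away from the conjugated double bond.

Step 6
Reactants: 11 ethyl acetate
Product: 14 1-(triisopropylsilyloxy)prop-1-yne, via lithium 1,1-dibromoprop-1-en-2-olate 12 (not isolated), via lithium prop-1-yn-1-olate 13 (not isolated)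
Conditions: CH2Br2, lithium 2,2,6,6-tetramethylpiperidide, THF, −78 °C; n-BuLi, −78 °C to rt; i-Pr3SiCl, −78 to 0 °C
Reagents that add atoms: dibromomethane, BrCBr; triisopropylsilyl chloride, CC(C)[Si](Cl)(C(C)C)C(C)C
Why: Kowalski ester homologation stopped at the ynolate; dibromomethyllithium adds to the ester, enolate 12 undergoes bromine–lithium exchange and 1,2-shift with loss of LiBr to ynolate 13, and the bulky silyl chloride reacts at oxygen.

Step 7
Reactants: 10 1-[(4R)-4-(tert-butyldimethylsilyloxy)-6,6-dimethyl-5,6-dihydro-4H-pyran-2-yl]-2-diazoethan-1-one; 14 1-(triisopropylsilyloxy)prop-1-yne (1.5 equiv)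
Product: 19 (4R)-4-(tert-butyldimethylsilyloxy)-2,2,6-trimethyl-7-(triisopropylsilyloxy)chroman-5-ol, via vinylketene 15 (not isolated), via vinylcyclobutenone 16 (not isolated), via dienylketene 17 (not isolated), via cyclohexadienone 18 (not isolated)
Conditions: hν (254 nm, low-pressure Hg lamp, Vycor), ClCH2CH2Cl, rt; then 80 °C
Reagents that add atoms: none
Why: Irradiation expels N2 and the dihydropyranyl group shifts to the carbene carbon (Wolff rearrangement), which makes the C8–C8a link and vinylketene 15. The nucleophilic methyl-bearing carbon of 14 attacks the ketene carbonyl carbon and ring closure gives cyclobutenone 16, a (2+2) addition that forms C5–C6 and C7–C8. On warming, 16 opens by a four-electron electrocyclic reaction to dienylketene 17, which closes the benzene ring by a thermal disrotatory six-electron electrocyclisation (C4a–C5) to cyclohexadienone 18, and enolisation gives phenol 19. The closest known reaction type is the Danheiser benzannulation of unsaturated diazoketones with siloxyalkynes. No stereocentre is created in 19: the transient centres of 16 and 18 are erased on aromatisation, and the C4 silyl ether lies outside the reacting π system, so the configuration from step 2 is kept. The selectivity needed is the regiochemistry of the (2+2) step, secured by the polarisation of the ynol ether and of the ketene, which puts methyl between the C5 hydroxyl and the C7 silyloxy group and leaves C8 as the only ring C–H. Excess alkyne and slow photochemical release of the ketene should limit ketene dimerisation and capture of the ketene by the phenol.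

Step 8
Reactants: 19 (4R)-4-(tert-butyldimethylsilyloxy)-2,2,6-trimethyl-7-(triisopropylsilyloxy)chroman-5-ol
Product: 20 (4R)-8-bromo-4-(tert-butyldimethylsilyloxy)-2,2,6-trimethyl-7-(triisopropylsilyloxy)chroman-5-ol
Conditions: NBS, CH2Cl2, −78 to 0 °C, dark
Reagents that add atoms: N-bromosuccinimide, O=C1CCC(=O)N1Br
Why: Electrophilic aromatic bromination at the only free ring position, para to the hydroxyl and ortho to two oxygens; succinimide is the only by-product, so the C4 silyl ether meets no acid.

Step 9
Reactants: 21 3-phenylpropanoic acid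
Product: 22 N-methoxy-N-methyl-3-phenylpropanamide
Conditions: CDI, CH2Cl2, rt; then MeNH(OMe)·HCl, rt
Reagents that add atoms: N,O-dimethylhydroxylamine hydrochloride, Cl.CNOC
Why: Amide formation through the acyl imidazole, a routine preparation of a Weinreb amide.

Step 10
Reactants: 20 (4R)-8-bromo-4-(tert-butyldimethylsilyloxy)-2,2,6-trimethyl-7-(triisopropylsilyloxy)chroman-5-ol; 22 N-methoxy-N-methyl-3-phenylpropanamide
Product: 24 1-[(4R)-4-(tert-butyldimethylsilyloxy)-5-hydroxy-2,2,6-trimethyl-7-(triisopropylsilyloxy)chroman-8-yl]-3-phenylpropan-1-one, via dilithio aryl phenoxide 23 (not isolated)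
Conditions: MeLi, THF, −78 °C; t-BuLi (2 equiv), −78 °C; then 22, −78 to 0 °C; aq NH4Cl
Reagents that add atoms: none
Why: The phenol is deprotonated first, bromine–lithium exchange then gives aryllithium 23, and its addition to the Weinreb amide stops at the chelated tetrahedral adduct, which releases the ketone on work-up; the bulky triisopropylsilyl group is chosen to resist O-to-C silyl shift at −78 °C.

Step 11
Reactants: 24 1-[(4R)-4-(tert-butyldimethylsilyloxy)-5-hydroxy-2,2,6-trimethyl-7-(triisopropylsilyloxy)chroman-8-yl]-3-phenylpropan-1-one
Product: 25 1-[(4R)-4,5,7-trihydroxy-2,2,6-trimethylchroman-8-yl]-3-phenylpropan-1-one (the target)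
Conditions: Bu4NF, AcOH (1:1), THF, 0 °C to rt
Reagents that add atoms: none
Why: Fluoride cleaves the aryl and the benzylic Si–O bonds, and acetic acid buffers the liberated phenoxides so that neither base nor acid ionises the C4–O bond; the configuration set in step 2 is retained.

## Compound list

1 | mesityl oxide (4-methylpent-3-en-2-one) | CC(C)=CC(C)=O | starting material
2 | diethyl oxalate | CCOC(=O)C(=O)OCC | starting material
3 | ethyl 6-methyl-2,4-dioxohept-5-enoate | CCOC(=O)C(=O)CC(=O)C=C(C)C | intermediate (not isolated)
4 | ethyl 6,6-dimethyl-4-oxo-5,6-dihydro-4H-pyran-2-carboxylate | CCOC(=O)C1=CC(=O)CC(C)(C)O1 | intermediate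
5 | ethyl (4R)-4-hydroxy-6,6-dimethyl-5,6-dihydro-4H-pyran-2-carboxylate | CCOC(=O)C1=C[C@H](O)CC(C)(C)O1 | intermediate
6 | ethyl (4R)-4-(tert-butyldimethylsilyloxy)-6,6-dimethyl-5,6-dihydro-4H-pyran-2-carboxylate | CCOC(=O)C1=C[C@H](O[Si](C)(C)C(C)(C)C)CC(C)(C)O1 | intermediate
7 | (4R)-4-(tert-butyldimethylsilyloxy)-N-methoxy-N,6,6-trimethyl-5,6-dihydro-4H-pyran-2-carboxamide | CON(C)C(=O)C1=C[C@H](O[Si](C)(C)C(C)(C)C)CC(C)(C)O1 | intermediate (not isolated)
8 | 1-[(4R)-4-(tert-butyldimethylsilyloxy)-6,6-dimethyl-5,6-dihydro-4H-pyran-2-yl]ethan-1-one | CC(=O)C1=C[C@H](O[Si](C)(C)C(C)(C)C)CC(C)(C)O1 | intermediate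
9 | 1-[(4R)-4-(tert-butyldimethylsilyloxy)-6,6-dimethyl-5,6-dihydro-4H-pyran-2-yl]-4,4,4-trifluorobutane-1,3-dione | O=C(CC(=O)C(F)(F)F)C1=C[C@H](O[Si](C)(C)C(C)(C)C)CC(C)(C)O1 | intermediate (not isolated)
10 | 1-[(4R)-4-(tert-butyldimethylsilyloxy)-6,6-dimethyl-5,6-dihydro-4H-pyran-2-yl]-2-diazoethan-1-one | [N-]=[N+]=CC(=O)C1=C[C@H](O[Si](C)(C)C(C)(C)C)CC(C)(C)O1 | intermediate
11 | ethyl acetate | CCOC(C)=O | starting material
12 | lithium 1,1-dibromoprop-1-en-2-olate | [Li+].CC([O-])=C(Br)Br | intermediate (not isolated)
13 | lithium prop-1-yn-1-olate | [Li+].CC#C[O-] | intermediate (not isolated)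
14 | 1-(triisopropylsilyloxy)prop-1-yne | CC#CO[Si](C(C)C)(C(C)C)C(C)C | intermediate
15 | 2-[(4R)-4-(tert-butyldimethylsilyloxy)-6,6-dimethyl-5,6-dihydro-4H-pyran-2-yl]ethen-1-one (vinylketene) | O=C=CC1=C[C@H](O[Si](C)(C)C(C)(C)C)CC(C)(C)O1 | intermediate (not isolated)
16 | 4-[(4R)-4-(tert-butyldimethylsilyloxy)-6,6-dimethyl-5,6-dihydro-4H-pyran-2-yl]-2-methyl-3-(triisopropylsilyloxy)cyclobut-2-en-1-one (both epimers at the ring CH) | CC1=C(O[Si](C(C)C)(C(C)C)C(C)C)C(C1=O)C1=C[C@H](O[Si](C)(C)C(C)(C)C)CC(C)(C)O1 | intermediate (not isolated)
17 | 4-[(4R)-4-(tert-butyldimethylsilyloxy)-6,6-dimethyl-5,6-dihydro-4H-pyran-2-yl]-2-methyl-3-(triisopropylsilyloxy)buta-1,3-dien-1-one (ketenyl and pyranyl groups cis) | O=C=C(C)/C(O[Si](C(C)C)(C(C)C)C(C)C)=C\C1=C[C@H](O[Si](C)(C)C(C)(C)C)CC(C)(C)O1 | intermediate (not isolated)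
18 | (4R)-4-(tert-butyldimethylsilyloxy)-2,2,6-trimethyl-7-(triisopropylsilyloxy)-2,3,4,4a-tetrahydro-5H-chromen-5-one (both epimers at C4a) | CC1=C(O[Si](C(C)C)(C(C)C)C(C)C)C=C2OC(C)(C)C[C@@H](O[Si](C)(C)C(C)(C)C)C2C1=O | intermediate (not isolated)
19 | (4R)-4-(tert-butyldimethylsilyloxy)-2,2,6-trimethyl-7-(triisopropylsilyloxy)chroman-5-ol | Cc1c(O[Si](C(C)C)(C(C)C)C(C)C)cc2c(c1O)[C@H](O[Si](C)(C)C(C)(C)C)CC(C)(C)O2 | intermediate
20 | (4R)-8-bromo-4-(tert-butyldimethylsilyloxy)-2,2,6-trimethyl-7-(triisopropylsilyloxy)chroman-5-ol | Cc1c(O[Si](C(C)C)(C(C)C)C(C)C)c(Br)c2c(c1O)[C@H](O[Si](C)(C)C(C)(C)C)CC(C)(C)O2 | intermediate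
21 | 3-phenylpropanoic acid | O=C(O)CCc1ccccc1 | starting material
22 | N-methoxy-N-methyl-3-phenylpropanamide | CON(C)C(=O)CCc1ccccc1 | intermediate
23 | lithium (4R)-4-(tert-butyldimethylsilyloxy)-8-lithio-2,2,6-trimethyl-7-(triisopropylsilyloxy)chroman-5-olate | Cc1c(O[Si](C(C)C)(C(C)C)C(C)C)c([Li])c2c(c1O[Li])[C@H](O[Si](C)(C)C(C)(C)C)CC(C)(C)O2 | intermediate (not isolated)
24 | 1-[(4R)-4-(tert-butyldimethylsilyloxy)-5-hydroxy-2,2,6-trimethyl-7-(triisopropylsilyloxy)chroman-8-yl]-3-phenylpropan-1-one | Cc1c(O[Si](C(C)C)(C(C)C)C(C)C)c(C(=O)CCc3ccccc3)c2c(c1O)[C@H](O[Si](C)(C)C(C)(C)C)CC(C)(C)O2 | intermediate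
25 | 1-[(4R)-4,5,7-trihydroxy-2,2,6-trimethylchroman-8-yl]-3-phenylpropan-1-one | Cc1c(O)c(C(=O)CCc2ccccc2)c2c(c1O)[C@H](O)CC(C)(C)O2 | target

## Step count and risks

Total step count: 11. Longest linear sequence: 9 steps (1, 2, 3, 4, 5, 7, 8, 10, 11); steps 6 and 9 supply the two side branches.

**Step 7 (key step).** The light-driven stage may be inefficient. Diazoketone and product phenol both absorb at 254 nm, the alkoxy-substituted vinylketene can dimerise or be captured by the phenol it has just formed, and secondary photolysis can erode the product. The fallback takes the light out of the ketene generation. It sets out from 10: Wolff rearrangement catalysed by AgOCOPh (monovalent silver) with Et3N in aqueous THF should give 2-[(4R)-4-(tert-butyldimethylsilyloxy)-6,6-dimethyl-5,6-dihydro-4H-pyran-2-yl]acetic acid F1, kept as its triethylammonium salt because of the enol ether. Oxalyl chloride should convert the salt into 2-[(4R)-4-(tert-butyldimethylsilyloxy)-6,6-dimethyl-5,6-dihydro-4H-pyran-2-yl]acetyl chloride F2. Dehydrochlorination of F2 with Et3N in toluene at 80 °C in the presence of 14 should regenerate vinylketene 15 in the dark, which would pass through 16, 17 and 18 and come back to the route at 19.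

**Step 2.** Facial discrimination may be poor, because the two flanks of the carbonyl group (CH= and CH2CMe2) differ little in size and the vinylogous-ester carbonyl is a weak Lewis base toward the catalyst. The fallback sets out from 4: reduction with NaBH4 and CeCl3·7H2O in MeOH at −78 °C (Luche conditions) should give racemic ethyl 4-hydroxy-6,6-dimethyl-5,6-dihydro-4H-pyran-2-carboxylate F3. Kinetic resolution by acylation with vinyl acetate on immobilised Candida antarctica lipase B is expected to acetylate the (R)-enantiomer, giving ethyl (4R)-4-acetoxy-6,6-dimethyl-5,6-dihydro-4H-pyran-2-carboxylate F4 and leaving ethyl (4S)-4-hydroxy-6,6-dimethyl-5,6-dihydro-4H-pyran-2-carboxylate F5. K2CO3 in EtOH would convert F4 into 5, where the route is rejoined, and F5 can be returned to 4 with MnO2. If the enzyme prefers the other enantiomer, the unreacted alcohol is 5 itself.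

**Step 10.** The triisopropylsilyl group may migrate from O7 to the lithiated C8, or the poorly soluble dilithio species may exchange incompletely or be protonated, before the hindered carbanion has added to the amide. The fallback sets out from 20 and uses a faster electrophile on a fully protected ring. Silylation with Et3SiOTf and 2,6-lutidine should give (4R)-8-bromo-4-(tert-butyldimethylsilyloxy)-2,2,6-trimethyl-5-(triethylsilyloxy)-7-(triisopropylsilyloxy)chromane F6. Exchange with t-BuLi at −78 °C and immediate addition of 3-phenylpropanal should give 1-[(4R)-4-(tert-butyldimethylsilyloxy)-2,2,6-trimethyl-5-(triethylsilyloxy)-7-(triisopropylsilyloxy)chroman-8-yl]-3-phenylpropan-1-ol F7 as a mixture of carbinol epimers. Dess–Martin periodinane should oxidise it to 1-[(4R)-4-(tert-butyldimethylsilyloxy)-2,2,6-trimethyl-5-(triethylsilyloxy)-7-(triisopropylsilyloxy)chroman-8-yl]-3-phenylpropan-1-one F8. The conditions of step 11 would then remove all three silyl groups, and the route is rejoined at 25.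

**Step 11.** The C4–O bond may ionise (racemisation or elimination to the 2H-chromene), or the hindered benzylic silyl ether may cleave incompletely, because three oxygen donors flank the benzylic position and the phenoxides formed are basic. The fallback sets out from 24 and separates the easy cleavage from the hard one. K2CO3 in MeOH should remove only the aryl silyl group and give 1-[(4R)-4-(tert-butyldimethylsilyloxy)-5,7-dihydroxy-2,2,6-trimethylchroman-8-yl]-3-phenylpropan-1-one F9. HF·pyridine buffered with excess pyridine in THF at 0 °C should then free the carbinol, and the route is rejoined at 25.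

**Step 5.** Deprotonation may occur in part at the γ-position (C4–H) through the enone, or the enolate may be acylated on oxygen, so that diazo transfer leaves methyl ketone unconverted. The fallback sets out from 6 and uses the classical acylation of diazomethane, which carries its own risk of dipolar addition to the conjugated double bond but has no enolate stage. LiOH in aqueous THF should give (4R)-4-(tert-butyldimethylsilyloxy)-6,6-dimethyl-5,6-dihydro-4H-pyran-2-carboxylic acid F10. Isobutyl chloroformate and N-methylmorpholine should give the mixed anhydride (4R)-4-(tert-butyldimethylsilyloxy)-6,6-dimethyl-5,6-dihydro-4H-pyran-2-carboxylic isobutyl carbonic anhydride F11. Ethereal CH2N2 at 0 °C should then give the diazoketone, and the route is rejoined at 10.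

## Further compounds

F1 | step 7 | 2-[(4R)-4-(tert-butyldimethylsilyloxy)-6,6-dimethyl-5,6-dihydro-4H-pyran-2-yl]acetic acid | OC(=O)CC1=C[C@H](O[Si](C)(C)C(C)(C)C)CC(C)(C)O1
F2 | step 7 | 2-[(4R)-4-(tert-butyldimethylsilyloxy)-6,6-dimethyl-5,6-dihydro-4H-pyran-2-yl]acetyl chloride | ClC(=O)CC1=C[C@H](O[Si](C)(C)C(C)(C)C)CC(C)(C)O1
F3 | step 2 | ethyl 4-hydroxy-6,6-dimethyl-5,6-dihydro-4H-pyran-2-carboxylate (racemate) | CCOC(=O)C1=CC(O)CC(C)(C)O1
F4 | step 2 | ethyl (4R)-4-acetoxy-6,6-dimethyl-5,6-dihydro-4H-pyran-2-carboxylate | CCOC(=O)C1=C[C@H](OC(C)=O)CC(C)(C)O1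
F5 | step 2 | ethyl (4S)-4-hydroxy-6,6-dimethyl-5,6-dihydro-4H-pyran-2-carboxylate | CCOC(=O)C1=C[C@@H](O)CC(C)(C)O1
F6 | step 10 | (4R)-8-bromo-4-(tert-butyldimethylsilyloxy)-2,2,6-trimethyl-5-(triethylsilyloxy)-7-(triisopropylsilyloxy)chromane | Cc1c(O[Si](C(C)C)(C(C)C)C(C)C)c(Br)c2c(c1O[Si](CC)(CC)CC)[C@H](O[Si](C)(C)C(C)(C)C)CC(C)(C)O2
F7 | step 10 | 1-[(4R)-4-(tert-butyldimethylsilyloxy)-2,2,6-trimethyl-5-(triethylsilyloxy)-7-(triisopropylsilyloxy)chroman-8-yl]-3-phenylpropan-1-ol (both carbinol epimers) | Cc1c(O[Si](C(C)C)(C(C)C)C(C)C)c(C(O)CCc3ccccc3)c2c(c1O[Si](CC)(CC)CC)[C@H](O[Si](C)(C)C(C)(C)C)CC(C)(C)O2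
F8 | step 10 | 1-[(4R)-4-(tert-butyldimethylsilyloxy)-2,2,6-trimethyl-5-(triethylsilyloxy)-7-(triisopropylsilyloxy)chroman-8-yl]-3-phenylpropan-1-one | Cc1c(O[Si](C(C)C)(C(C)C)C(C)C)c(C(=O)CCc3ccccc3)c2c(c1O[Si](CC)(CC)CC)[C@H](O[Si](C)(C)C(C)(C)C)CC(C)(C)O2
F9 | step 11 | 1-[(4R)-4-(tert-butyldimethylsilyloxy)-5,7-dihydroxy-2,2,6-trimethylchroman-8-yl]-3-phenylpropan-1-one | Cc1c(O)c(C(=O)CCc3ccccc3)c2c(c1O)[C@H](O[Si](C)(C)C(C)(C)C)CC(C)(C)O2
F10 | step 5 | (4R)-4-(tert-butyldimethylsilyloxy)-6,6-dimethyl-5,6-dihydro-4H-pyran-2-carboxylic acid | OC(=O)C1=C[C@H](O[Si](C)(C)C(C)(C)C)CC(C)(C)O1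
F11 | step 5 | (4R)-4-(tert-butyldimethylsilyloxy)-6,6-dimethyl-5,6-dihydro-4H-pyran-2-carboxylic isobutyl carbonic anhydride | CC(C)COC(=O)OC(=O)C1=C[C@H](O[Si](C)(C)C(C)(C)C)CC(C)(C)O1
A1 | alternative 1 | (R)-1-[5,7-bis(benzyloxy)-4-hydroxy-2,2,6-trimethylchroman-8-yl]-3-phenylpropan-1-one | Cc1c(OCc2ccccc2)c(C(=O)CCc2ccccc2)c2c(c1OCc1ccccc1)[C@H](O)CC(C)(C)O2
A2 | alternative 1 | (R)-5,7-bis(benzyloxy)-8-bromo-2,2,6-trimethylchroman-4-ol | Cc1c(OCc2ccccc2)c(Br)c2c(c1OCc1ccccc1)[C@H](O)CC(C)(C)O2
A3 | alternative 1 | 9-(2-phenylethyl)-9-borabicyclo[3.3.1]nonane | C(Cc1ccccc1)B1C2CCCC1CCC2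
A4 | alternative 1 | carbon monoxide | [C-]#[O+]
A5 | alternative 2 | 5,7-bis(benzyloxy)-2,2,6-trimethyl-2H-chromene | Cc1c(OCc2ccccc2)cc2c(c1OCc1ccccc1)C=CC(C)(C)O2
A6 | alternative 2 | 3,5-bis(benzyloxy)-4-methyl-2-(trimethylsilyl)phenyl trifluoromethanesulfonate | Cc1c(OCc2ccccc2)cc(OS(=O)(=O)C(F)(F)F)c([Si](C)(C)C)c1OCc1ccccc1
A7 | alternative 2 | 3-methylbut-2-enal | CC(C)=CC=O
A8 | alternative 3 | (R)-5,7-bis(benzyloxy)-2,2,6-trimethylchroman-4-ol | Cc1c(OCc2ccccc2)cc2c(c1OCc1ccccc1)[C@H](O)CC(C)(C)O2
A9 | alternative 3 | 2,4-bis(benzyloxy)-6-hydroxy-3-methylbenzaldehyde | Cc1c(OCc2ccccc2)cc(O)c(C=O)c1OCc1ccccc1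
A10 | alternative 3 | 2-methylpropene | CC(C)=C
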